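## Remarks on the chemistry (corrections and assumptions)

- **Stereochemical label.** The siloxyalkyne 14 and the benzannulation product 19 must be the threo (syn) diastereomers, (4S,5S) and (2S,3S). Calling them erythro would be an error: an inverting Mitsunobu closure at C2 turns threo into the 2,3-trans ring of catechin and erythro into the 2,3-cis ring of the epicatechin series. A kinetic-resolution epoxidation of an aryl vinyl carbinol followed by acetylide opening would give the erythro series, so the chain is built instead by a chelation-controlled aryl addition.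
- **O7 protecting group.** The cyclobutenone carries an allyl ether in place of a 4-methoxybenzyl ether; the skeleton and the bonds formed in the key step are unchanged. Quinone oxidants such as DDQ are known to abstract hydride from C4 of 5,7-dioxygenated flavans, and acidolysis would release a benzyl cation beside a phloroglucinol ring and an ionisable C2–O1 bond. Allyl is removed by zerovalent palladium under neutral conditions.
- **Starting materials.** Ring B enters as an aryl Grignard reagent because only the chelate-controlled addition to an α-benzyloxy aldehyde gives the threo alcohol with the right protecting pattern. The galloyl unit is bought already benzylated.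
- **Assumption.** Compounds 4, 9 and 23 are taken to be commercially available.

## Structural features

The target is a flavan-3-ol. Ring A, a phloroglucinol-type benzene ring, is fused through C4a and C8a to the dihydropyran ring C (O1, C2, C3, C4); C2 carries the catechol ring B, C3 a hydroxyl, and O7 a galloyl ester. The only stereocentres, C2 (R) and C3 (S), are neighbours in ring C and trans; C2 is a benzylic ether carbon next to an electron-rich aryl group and can ionise, so it is best set late by a defined displacement. The aryl gallate is cleaved by base and nucleophiles, the free catechol and pyrogallol units oxidise in air, and the electron-rich ring A exposes C4 to hydride abstraction and C6/C8 to carbocations; all phenols are therefore unmasked in one neutral final step. The real difficulty is regiochemical: the oxygens on C5, C7 and C8a surround C4a, the one ring A carbon that bears carbon, and must play three roles (O1 closes ring C, O5 ends free, O7 carries the gallate), although O5 and O7 of a preformed catechin are hard to tell apart. The key step uses this pattern: an alkyne supplies C4a (with the chiral chain) and C5 (with a silyloxy group), and a four-carbon vinylketene supplies C8a (as the carbonyl that becomes the free phenol), C8, C7 (with its alkoxy group) and C6. The C2–C3 unit travels through the ring construction as an open-chain threo 1,2-dioxygenated fragment, and O1–C2 is closed afterwards with inversion.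

## Logic of the disconnections

**26 to 25.** Six O–benzyl bonds are traced back (two on ring B, one on O3, three on the galloyl unit). One neutral hydrogenolysis then releases the air-sensitive polyphenol without base, which the aryl ester would not survive. Nothing is simplified in the skeleton, but all sensitive functions stay masked until the end. The demand is that benzyl is never needed as a temporary group and that the benzylic C2–O1 bond survives.

**25 to 24.** The O5–Si bond is restored. The silyl ether is the form in which O5 leaves the ring construction, and keeping it through the acylation makes the 7-OH the only nucleophile. The demand is a fluoride cleavage buffered so that the aryl ester is not attacked.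

**24 to 22 and 23.** The acyl C–O bond between O7 and the galloyl carbonyl is cut. This splits off the whole ring D unit as a stable, fully benzylated acid and leaves a mono-phenol. The forward step needs no regiocontrol, provided 22 has exactly one free hydroxyl.

**22 to 21.** The O7–allyl bond is restored. O7 needs a group that survives heat, ketenes, mild acid and Mitsunobu conditions and then leaves without oxidant, acid or cation, because C4, C6, C8 and the C2–O1 bond of 21 are sensitive to all three. The demand is a palladium-catalysed allyl transfer that leaves benzyl and silyl ethers alone.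

**21 to 20.** The O1–C2 bond is cut. This opens ring C to a 1,3-diarylpropane with a benzylic alcohol and one free phenol, so the two stereocentres become those of an acyclic 1,2-dioxygenated unit that can be made by acyclic stereocontrol. The closure must invert C2, so 20 must be threo (2S,3S), and with it 19 and 14; an erythro chain would close to the 2,3-cis ring. O3 must be blocked by a non-participating ether and only one phenol may be free.

**20 to 19.** The benzylic O–Si bond is restored. The silyl ether hides the only alcohol from the ketenes of the benzannulation. The demand is a cleavage mild enough to spare the aryl silyl ether and not ionise the benzylic position.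

**19 to 3 and 14.** The bonds C4a–C8a, C5–C6 and C8–C8a are cut, so ring A falls apart into a four-carbon and a two-carbon piece. This is the strategic cut: 19 has three chemically different ring A oxygens (free, silylated, allylated), and the disconnection assigns each to a different origin, so no selective protection of a phloroglucinol is ever needed. The gain is the whole aromatic ring and its differentiation in one step. The demands are complete regiocontrol in the union of the two pieces and survival of the chain stereocentres and the benzylic silyl ether on heating.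

**3 to 1 and 2.** The C3–O bond of the vinylogous ester is exchanged. 1 is a purchasable four-carbon ring and 2 supplies the removable O7 substituent. The demand is an exchange that does not open the strained ring.

**14 to 12, and 12 to 11.** The alkyne C–O bond and the two O–Si bonds are cut. A terminal alkyne is a robust carrier for the future C4a–C5 unit and can be oxidised to the ynolate at the last moment, so the sensitive siloxyalkyne exists for one step only. The demands are a base that spares the benzyl ethers and silylation of the ynolate on oxygen.

**11 to 8 and 9 (through 10).** The C–C bond between the benzylic carbon (future C2) and ring B (C1′) is cut. This sets the second stereocentre relative to the first by chelation and gives the benzylic hydroxyl free and the neighbouring oxygen benzylated, exactly the pattern the end game needs. The demand is high chelate control in the addition and an aldehyde that keeps its α-configuration.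

**8 to 7, 6, 5 and 4.** The aldehyde is traced to a primary alcohol and its trityl ether, the O-benzyl bond is removed, and the C–C bond between the propargylic carbon (future C4) and the alkyne is cut at an epoxide. C3 thus comes from the chiral pool as 4, with no resolution and no loss of half the material. The demands are opening at the terminal epoxide carbon only and a protecting group on the primary oxygen that cannot migrate during benzylation.

## Other disconnections considered

**Alternative 1:** The cut is at C3–C4 and C2–C1′, around a three-carbon unit with boron on C3. Vinyllithium adds to the ring A benzylboronic ester A1, and Pd(OAc)2 with a Mandyphos-type bisphosphine couples the resulting ate complex with the ring B triflate A2. The arylpalladium species (divalent palladium) activates the vinyl group, the benzyl group migrates from boron to carbon (C3–C4), and reductive elimination forms C2–C1′ to give boronate A3.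
- *In favour:* two C–C bonds and the C3 stereocentre are made in one catalytic enantioselective step from two simple arenes, and oxidation of C–B to C–OH is stereoretentive. Ring A of A1 is symmetric about C4a with O7 already distinct, so the oxygen problem is solved by symmetry; on this point the alternative is the equal of the chosen plan.
- *Against:* A3 has C2 as a methylene. O1–C2 and the C2 stereocentre would have to come from a later benzylic C–H oxidation of a 1,3-diarylpropane whose other benzylic position, C4 on the more electron-rich ring A, is the one oxidants prefer. Migration of a hindered 2,6-disubstituted benzyl group is less well documented than alkyl or aryl migration, and direct transfer of the benzyl group to palladium is a plausible competing path.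
- *Comparison:* the chosen plan brings C2 in at the alcohol oxidation level and never needs a C–H oxidation. Mechanistically both rest on well-defined sequences. The alternative sets absolute configuration by a catalyst and would reach the C6–C3–C6 skeleton in fewer steps, and on both counts it is the better plan; the unsolved closure of ring C is likely to cost more than is saved.

**Alternative 2:** The cut is O1–C2, made from a C2 methylene. Anodic oxidation of ring B in the diarylpropanol ether A4 removes two electrons and the C2 proton, and one of the two equivalent ring A phenols traps the benzylic cation to give A5, which is identical with 25.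
- *In favour:* the ring A diol is symmetric, so the cyclisation itself separates O1 from O5 with no protecting group on either; this is more economical than the chosen plan. A5 is one step from the target, so the end game would be shorter; here the alternative is the better plan on step economy. C2 would be set by the neighbouring C3 ether in favour of the trans ring, comparable to the chosen closure.
- *Against:* the anode must oxidise a catechol diether in the presence of a ring bearing two free phenols, which are expected to be oxidised more easily and to follow phenoxonium or coupling pathways. C4 is also benzylic, six benzyl ethers offer further benzylic C–H bonds, and the product flavan is at least as oxidisable as A4. Documented anodic benzylic etherifications concern simple alkylarenes rather than polyphenols. C3 must still be made enantiopure by other means.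
- *Comparison:* the alternative is shorter and leaner in protecting groups, but its selectivity depends on an ordering of oxidation potentials that is unfavourable here. The chosen plan is longer but every selectivity is fixed by structure.

**Alternative 3:** The cut is C3–C4 and O1–C2 in one [4+2] step. A chiral BINOL-derived phosphoric acid dehydrates the ortho-hydroxybenzyl alcohol A6 to the ortho-quinone methide A7, which adds across the (E)-styrylsilane A8 to give the 2,3-trans silyl chroman A9; a Fleming–Tamao oxidation would then turn C–Si into C3–OH with retention.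
- *In favour:* ring C and both stereocentres arise in one convergent step. The trans relationship follows stereospecifically from the alkene geometry, which is the equal of, or better than, an inverting displacement at an ionisable carbon. The aryl group and the β-silicon effect agree on the regiochemistry, and the step count to the flavan core would be lower; on convergence and step economy the alternative is the better plan.
- *Against:* A6 must already have O1 free, O5 benzylated and O7 silylated, which is the differentiation the chosen plan obtains by construction. If the cycloaddition is stepwise, the β-silyl cation can lose silicon and give a 1,3-diarylpropene. Enantiocontrol over a styrylsilane that offers the catalyst no hydrogen-bond handle is uncertain. Oxidation of the dimethylphenylsilyl group needs an electrophile (HBF4, Hg(OAc)2 or a bromine source with peracid), for which C6 and C8 of ring A and the benzylated catechol would compete.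
- *Comparison:* the alternative is the more elegant ring C construction, but it moves the hard problem into the synthesis of A6 and into a harsh silicon oxidation on an electron-rich flavan. The chosen plan spends more steps on the chain and gains a ring A whose oxygens are distinguished from the outset.

Key step: step 9

## Route

Step 1
Reactants: 1 3-ethoxycyclobut-2-en-1-one; 2 prop-2-en-1-ol (allyl alcohol)
Product: 3 3-(allyloxy)cyclobut-2-en-1-one
Conditions: 2 as solvent, camphorsulfonic acid (2 mol%), 25 °C; EtOH stripped under reduced pressure, repeated once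
Reagents that add atoms: none
Why: Acid-catalysed exchange of a vinylogous ester: protonation at the carbonyl oxygen gives a 1,3-dioxygenated cyclobutenyl cation, the alcohol in excess adds at C3 and ethanol is lost. Removal of ethanol drives the equilibrium, and allyl alcohol is not acid-sensitive.

Step 2
Reactants: 4 (S)-glycidyl trityl ether [(2S)-2-[(triphenylmethoxy)methyl]oxirane]
Product: 5 (2S)-1-(triphenylmethoxy)pent-4-yn-2-ol
Conditions: LiC≡CH·H2NCH2CH2NH2, DMSO, 0 °C → rt
Reagents that add atoms: lithium acetylide–ethylenediamine complex, [Li]C#C.NCCN
Why: SN2 opening of the terminal epoxide at its unsubstituted carbon by the acetylide; the stereocentre is not touched and keeps the S configuration.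

Step 3
Reactants: 5 (2S)-1-(triphenylmethoxy)pent-4-yn-2-ol
Product: 6 (4S)-4-(benzyloxy)-5-(triphenylmethoxy)pent-1-yne
Conditions: NaH, BnBr, Bu4NI (cat.), THF/DMF, 0 °C → rt
Reagents that add atoms: benzyl bromide, BrCc1ccccc1
Why: Williamson etherification of the secondary alkoxide; the trityl ether cannot migrate, and NaH does not deprotonate the terminal alkyne at this temperature.

Step 4
Reactants: 6 (4S)-4-(benzyloxy)-5-(triphenylmethoxy)pent-1-yne
Product: 7 (2S)-2-(benzyloxy)pent-4-yn-1-ol
Conditions: TsOH·H2O (cat.), MeOH/CH2Cl2, rt
Reagents that add atoms: none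
Why: Acid-catalysed solvolysis of the trityl ether through the trityl cation, which methanol traps; the benzyl ether and the alkyne are inert.

Step 5
Reactants: 7 (2S)-2-(benzyloxy)pent-4-yn-1-ol
Product: 8 (2S)-2-(benzyloxy)pent-4-ynal
Conditions: Dess–Martin periodinane, CH2Cl2, 0 °C → rt; used crude at once
Reagents that add atoms: none
Why: Dess–Martin oxidation under non-basic conditions should give the α-benzyloxy aldehyde without epimerisation; immediate use avoids racemisation on storage or silica.

Step 6
Reactants: 8 (2S)-2-(benzyloxy)pent-4-ynal; 9 4-bromo-1,2-bis(benzyloxy)benzene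
Product: 11 (1S,2S)-2-(benzyloxy)-1-[3,4-bis(benzyloxy)phenyl]pent-4-yn-1-ol, via arylmagnesium bromide 10 (not isolated)
Conditions: 9, Mg, THF, rt; then 8, MgBr2·OEt2, CH2Cl2, −78 °C
Reagents that add atoms: none
Why: Cram-chelate addition: magnesium bridges the carbonyl and benzyloxy oxygens in a five-membered chelate and the aryl group enters from the face opposite the propargyl group, which sets C1 as S and gives the threo (syn) arrangement. Addition to the chelated aldehyde at −78 °C is much faster than deprotonation of the terminal alkyne.

Step 7
Reactants: 11 (1S,2S)-2-(benzyloxy)-1-[3,4-bis(benzyloxy)phenyl]pent-4-yn-1-ol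
Product: 12 {[(1S,2S)-2-(benzyloxy)-1-[3,4-bis(benzyloxy)phenyl]pent-4-yn-1-yl]oxy}(triethyl)silane
Conditions: Et3SiCl, imidazole, CH2Cl2, 0 °C → rt
Reagents that add atoms: chlorotriethylsilane, CC[Si](Cl)(CC)CC
Why: Standard silylation of a secondary benzylic alcohol; the triethylsilyl ether masks the only protic group before the ynolate and ketene chemistry and can later be removed by mild acid without loss of an aryl silyl ether.

Step 8
Reactants: 12 {[(1S,2S)-2-(benzyloxy)-1-[3,4-bis(benzyloxy)phenyl]pent-4-yn-1-yl]oxy}(triethyl)silane
Product: 14 (4S,5S)-4-(benzyloxy)-5-[3,4-bis(benzyloxy)phenyl]-5-[(triethylsilyl)oxy]-1-[(triisopropylsilyl)oxy]pent-1-yne, via lithium ynolate 13 (not isolated)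
Conditions: LiN(SiMe3)2 (2.2 equiv), THF, −78 °C; t-BuOOH (anhydrous), −78 → 0 °C; i-Pr3SiOTf, −78 °C; filtration through base-washed silica
Reagents that add atoms: tert-butyl hydroperoxide, CC(C)(C)OO; triisopropylsilyl trifluoromethanesulfonate, CC(C)[Si](OS(=O)(=O)C(F)(F)F)(C(C)C)C(C)C
Why: Oxidation of the lithium acetylide by lithium tert-butyl peroxide (electrophilic oxygen transfer with loss of tert-butoxide) gives the lithium ynolate, which the bulky silyl triflate captures on oxygen. The amide base is too weak to deprotonate benzylic ether positions, and no stereocentre is involved.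

Step 9
Reactants: 3 3-(allyloxy)cyclobut-2-en-1-one; 14 (4S,5S)-4-(benzyloxy)-5-[3,4-bis(benzyloxy)phenyl]-5-[(triethylsilyl)oxy]-1-[(triisopropylsilyl)oxy]pent-1-yne
Product: 19 5-(allyloxy)-2-{(2S,3S)-2-(benzyloxy)-3-[3,4-bis(benzyloxy)phenyl]-3-[(triethylsilyl)oxy]propyl}-3-[(triisopropylsilyl)oxy]phenol, via vinylketene 15 (not isolated), via 4-vinylcyclobutenone 16 (not isolated), via dienylketene 17 (not isolated), via cyclohexa-2,4-dienone 18 (not isolated)
Conditions: toluene, 80 °C (3, 1.2 equiv, added over 2 h), then 110 °C, argon
Reagents that add atoms: none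
Why: This is a Danheiser benzannulation of a cyclobutenone with a siloxyalkyne. Heat opens 3 by four-electron electrocyclic ring opening to vinylketene 15, whose ketene carbon is attacked by the carbon-substituted, nucleophilic terminus of the siloxyalkyne in a regiospecific [2+2] cycloaddition that forms C8a–C4a and C6–C5 and gives 16. A second four-electron ring opening gives dienylketene 17, which closes ring A by a six-electron disrotatory electrocyclisation (C8–C8a) to 18, and tautomerisation gives the phenol. The ketene carbonyl becomes the free 8a-OH, the alkyne oxygen the 5-O-silyl ether and the cyclobutenone alkoxy group the 7-O-allyl ether, so the three ring A oxygens emerge differentiated. No lasting stereocentre is created (the sp3 ring carbon of 16 disappears on ring opening), and the two chain stereocentres are remote from the reacting π-system and not epimerisable under neutral thermal conditions. The only selectivity needed is regiochemical, and it is fixed by the polarisation of the ynol ether, the same polarity by which ketene and an alkoxyacetylene give a 3-alkoxycyclobutenone. Slow addition of 3 keeps 15 dilute so that it is captured by the alkyne and not by the phenolic product or by itself; relief of ring strain and aromatisation drive the cascade.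

Step 10
Reactants: 19 5-(allyloxy)-2-{(2S,3S)-2-(benzyloxy)-3-[3,4-bis(benzyloxy)phenyl]-3-[(triethylsilyl)oxy]propyl}-3-[(triisopropylsilyl)oxy]phenol
Product: 20 5-(allyloxy)-2-{(2S,3S)-2-(benzyloxy)-3-[3,4-bis(benzyloxy)phenyl]-3-hydroxypropyl}-3-[(triisopropylsilyl)oxy]phenol
Conditions: AcOH/THF/H2O (3:1:1), rt
Reagents that add atoms: none
Why: Solvolysis of the alkyl triethylsilyl ether in aqueous acetic acid; the hindered aryl triisopropylsilyl ether, the allyl ether and the benzyl ethers should be stable, and the medium is too weakly acidic to ionise the benzylic alcohol.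

Step 11
Reactants: 20 5-(allyloxy)-2-{(2S,3S)-2-(benzyloxy)-3-[3,4-bis(benzyloxy)phenyl]-3-hydroxypropyl}-3-[(triisopropylsilyl)oxy]phenol
Product: 21 (2R,3S)-7-(allyloxy)-3-(benzyloxy)-2-[3,4-bis(benzyloxy)phenyl]-5-[(triisopropylsilyl)oxy]chromane
Conditions: PPh3, DIAD, THF (0.02 M), 0 °C → rt
Reagents that add atoms: none
Why: Intramolecular Mitsunobu etherification: the benzylic alcohol is activated as its alkoxyphosphonium ion and displaced by the only free phenol (6-exo-tet) with inversion, so 3S of the chain becomes 2R of the chroman and the ring is 2,3-trans. Any ionisation at the electron-rich benzylic carbon should lead to the same, more stable trans isomer.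

Step 12
Reactants: 21 (2R,3S)-7-(allyloxy)-3-(benzyloxy)-2-[3,4-bis(benzyloxy)phenyl]-5-[(triisopropylsilyl)oxy]chromane
Product: 22 (2R,3S)-3-(benzyloxy)-2-[3,4-bis(benzyloxy)phenyl]-5-[(triisopropylsilyl)oxy]chroman-7-ol
Conditions: Pd(PPh3)4 (5 mol%), morpholine (10 equiv), THF, rt
Reagents that add atoms: none
Why: Tsuji–Trost deallylation: zerovalent palladium ionises the aryl allyl ether to a π-allyl complex and the phenoxide, and morpholine takes up the allyl group irreversibly. No acid, oxidant or carbocation is involved, so C4, the C2–O1 bond, the benzyl ethers and the silyl ether are not at risk.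

Step 13
Reactants: 22 (2R,3S)-3-(benzyloxy)-2-[3,4-bis(benzyloxy)phenyl]-5-[(triisopropylsilyl)oxy]chroman-7-ol; 23 3,4,5-tris(benzyloxy)benzoic acid
Product: 24 (2R,3S)-3-(benzyloxy)-2-[3,4-bis(benzyloxy)phenyl]-5-[(triisopropylsilyl)oxy]chroman-7-yl 3,4,5-tris(benzyloxy)benzoate
Conditions: EDC·HCl, DMAP, CH2Cl2, rt
Reagents that add atoms: none
Why: Steglich esterification of the single free phenol; DMAP transfers the acyl group from the O-acylisourea, and every other oxygen is blocked, so no regiochemical question arises.

Step 14
Reactants: 24 (2R,3S)-3-(benzyloxy)-2-[3,4-bis(benzyloxy)phenyl]-5-[(triisopropylsilyl)oxy]chroman-7-yl 3,4,5-tris(benzyloxy)benzoate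
Product: 25 (2R,3S)-3-(benzyloxy)-2-[3,4-bis(benzyloxy)phenyl]-5-hydroxychroman-7-yl 3,4,5-tris(benzyloxy)benzoate
Conditions: Bu4NF, AcOH, THF, 0 °C
Reagents that add atoms: none
Why: Fluoride cleaves the aryl O–Si bond; acetic acid buffers the phenoxide so that the aryl gallate is neither transesterified nor hydrolysed.

Step 15
Reactants: 25 (2R,3S)-3-(benzyloxy)-2-[3,4-bis(benzyloxy)phenyl]-5-hydroxychroman-7-yl 3,4,5-tris(benzyloxy)benzoate
Product: 26 (2R,3S)-2-(3,4-dihydroxyphenyl)-3,5-dihydroxychroman-7-yl 3,4,5-trihydroxybenzoate
Conditions: H2 (1 atm), Pd(OH)2/C, THF/MeOH, rt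
Reagents that add atoms: none
Why: Hydrogenolysis of the six benzyl ethers under neutral conditions; the aryl ester and both stereocentres are not affected, and the reaction is stopped at complete debenzylation so that the benzylic C2–O1 bond is not opened.

## Compound list

1 | 3-ethoxycyclobut-2-en-1-one | CCOC1=CC(=O)C1 | starting material
2 | prop-2-en-1-ol (allyl alcohol) | C=CCO | starting material
3 | 3-(allyloxy)cyclobut-2-en-1-one | C=CCOC1=CC(=O)C1 | intermediate
4 | (S)-glycidyl trityl ether, (2S)-2-[(triphenylmethoxy)methyl]oxirane | C1O[C@@H]1COC(c1ccccc1)(c1ccccc1)c1ccccc1 | starting material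
5 | (2S)-1-(triphenylmethoxy)pent-4-yn-2-ol | C#CC[C@H](O)COC(c1ccccc1)(c1ccccc1)c1ccccc1 | intermediate
6 | (4S)-4-(benzyloxy)-5-(triphenylmethoxy)pent-1-yne | C#CC[C@H](OCc1ccccc1)COC(c1ccccc1)(c1ccccc1)c1ccccc1 | intermediate
7 | (2S)-2-(benzyloxy)pent-4-yn-1-ol | C#CC[C@H](OCc1ccccc1)CO | intermediate
8 | (2S)-2-(benzyloxy)pent-4-ynal | C#CC[C@H](OCc1ccccc1)C=O | intermediate
9 | 4-bromo-1,2-bis(benzyloxy)benzene | Brc1ccc(OCc2ccccc2)c(OCc2ccccc2)c1 | starting material
10 | [3,4-bis(benzyloxy)phenyl]magnesium bromide | Br[Mg]c1ccc(OCc2ccccc2)c(OCc2ccccc2)c1 | intermediate (not isolated)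
11 | (1S,2S)-2-(benzyloxy)-1-[3,4-bis(benzyloxy)phenyl]pent-4-yn-1-ol (threo) | C#CC[C@H](OCc1ccccc1)[C@@H](O)c1ccc(OCc2ccccc2)c(OCc2ccccc2)c1 | intermediate
12 | {[(1S,2S)-2-(benzyloxy)-1-[3,4-bis(benzyloxy)phenyl]pent-4-yn-1-yl]oxy}(triethyl)silane | C#CC[C@H](OCc1ccccc1)[C@@H](O[Si](CC)(CC)CC)c1ccc(OCc2ccccc2)c(OCc2ccccc2)c1 | intermediate
13 | lithium (4S,5S)-4-(benzyloxy)-5-[3,4-bis(benzyloxy)phenyl]-5-[(triethylsilyl)oxy]pent-1-yn-1-olate | [Li]OC#CC[C@H](OCc1ccccc1)[C@@H](O[Si](CC)(CC)CC)c1ccc(OCc2ccccc2)c(OCc2ccccc2)c1 | intermediate (not isolated)
14 | (4S,5S)-4-(benzyloxy)-5-[3,4-bis(benzyloxy)phenyl]-5-[(triethylsilyl)oxy]-1-[(triisopropylsilyl)oxy]pent-1-yne (threo) | CC(C)[Si](C(C)C)(C(C)C)OC#CC[C@H](OCc1ccccc1)[C@@H](O[Si](CC)(CC)CC)c1ccc(OCc2ccccc2)c(OCc2ccccc2)c1 | intermediate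
15 | 3-(allyloxy)buta-1,3-dien-1-one (vinylketene) | C=CCOC(=C)C=C=O | intermediate (not isolated)
16 | 4-[1-(allyloxy)ethenyl]-2-{(2S,3S)-2-(benzyloxy)-3-[3,4-bis(benzyloxy)phenyl]-3-[(triethylsilyl)oxy]propyl}-3-[(triisopropylsilyl)oxy]cyclobut-2-en-1-one (either configuration at the ring CH) | C=CCOC(=C)C1C(=O)C(C[C@H](OCc2ccccc2)[C@@H](O[Si](CC)(CC)CC)c2ccc(OCc3ccccc3)c(OCc3ccccc3)c2)=C1O[Si](C(C)C)(C(C)C)C(C)C | intermediate (not isolated)
17 | 5-(allyloxy)-2-{(2S,3S)-2-(benzyloxy)-3-[3,4-bis(benzyloxy)phenyl]-3-[(triethylsilyl)oxy]propyl}-3-[(triisopropylsilyl)oxy]hexa-1,3,5-trien-1-one (dienylketene) | C=CCOC(=C)C=C(O[Si](C(C)C)(C(C)C)C(C)C)C(C[C@H](OCc1ccccc1)[C@@H](O[Si](CC)(CC)CC)c1ccc(OCc2ccccc2)c(OCc2ccccc2)c1)=C=O | intermediate (not isolated)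
18 | 5-(allyloxy)-2-{(2S,3S)-2-(benzyloxy)-3-[3,4-bis(benzyloxy)phenyl]-3-[(triethylsilyl)oxy]propyl}-3-[(triisopropylsilyl)oxy]cyclohexa-2,4-dien-1-one | O=C1CC(OCC=C)=CC(O[Si](C(C)C)(C(C)C)C(C)C)=C1C[C@H](OCc1ccccc1)[C@@H](O[Si](CC)(CC)CC)c1ccc(OCc2ccccc2)c(OCc2ccccc2)c1 | intermediate (not isolated)
19 | 5-(allyloxy)-2-{(2S,3S)-2-(benzyloxy)-3-[3,4-bis(benzyloxy)phenyl]-3-[(triethylsilyl)oxy]propyl}-3-[(triisopropylsilyl)oxy]phenol (threo) | C=CCOc1cc(O)c(C[C@H](OCc2ccccc2)[C@@H](O[Si](CC)(CC)CC)c2ccc(OCc3ccccc3)c(OCc3ccccc3)c2)c(O[Si](C(C)C)(C(C)C)C(C)C)c1 | intermediate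
20 | 5-(allyloxy)-2-{(2S,3S)-2-(benzyloxy)-3-[3,4-bis(benzyloxy)phenyl]-3-hydroxypropyl}-3-[(triisopropylsilyl)oxy]phenol | C=CCOc1cc(O)c(C[C@H](OCc2ccccc2)[C@@H](O)c2ccc(OCc3ccccc3)c(OCc3ccccc3)c2)c(O[Si](C(C)C)(C(C)C)C(C)C)c1 | intermediate
21 | (2R,3S)-7-(allyloxy)-3-(benzyloxy)-2-[3,4-bis(benzyloxy)phenyl]-5-[(triisopropylsilyl)oxy]chromane | C=CCOc1cc(O[Si](C(C)C)(C(C)C)C(C)C)c2c(c1)O[C@H](c1ccc(OCc3ccccc3)c(OCc3ccccc3)c1)[C@@H](OCc1ccccc1)C2 | intermediate
22 | (2R,3S)-3-(benzyloxy)-2-[3,4-bis(benzyloxy)phenyl]-5-[(triisopropylsilyl)oxy]chroman-7-ol | Oc1cc(O[Si](C(C)C)(C(C)C)C(C)C)c2c(c1)O[C@H](c1ccc(OCc3ccccc3)c(OCc3ccccc3)c1)[C@@H](OCc1ccccc1)C2 | intermediate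
23 | 3,4,5-tris(benzyloxy)benzoic acid | O=C(O)c1cc(OCc2ccccc2)c(OCc2ccccc2)c(OCc2ccccc2)c1 | starting material
24 | (2R,3S)-3-(benzyloxy)-2-[3,4-bis(benzyloxy)phenyl]-5-[(triisopropylsilyl)oxy]chroman-7-yl 3,4,5-tris(benzyloxy)benzoate | O=C(Oc1cc(O[Si](C(C)C)(C(C)C)C(C)C)c2c(c1)O[C@H](c1ccc(OCc3ccccc3)c(OCc3ccccc3)c1)[C@@H](OCc1ccccc1)C2)c1cc(OCc2ccccc2)c(OCc2ccccc2)c(OCc2ccccc2)c1 | intermediate
25 | (2R,3S)-3-(benzyloxy)-2-[3,4-bis(benzyloxy)phenyl]-5-hydroxychroman-7-yl 3,4,5-tris(benzyloxy)benzoate | O=C(Oc1cc(O)c2c(c1)O[C@H](c1ccc(OCc3ccccc3)c(OCc3ccccc3)c1)[C@@H](OCc1ccccc1)C2)c1cc(OCc2ccccc2)c(OCc2ccccc2)c(OCc2ccccc2)c1 | intermediate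
26 | (2R,3S)-2-(3,4-dihydroxyphenyl)-3,5-dihydroxychroman-7-yl 3,4,5-trihydroxybenzoate | O=C(Oc1cc(O)c2c(c1)O[C@H](c1ccc(O)c(O)c1)[C@@H](O)C2)c1cc(O)c(O)c(O)c1 | target

## Step count and least certain steps

Total step count: 15. Longest linear sequence: 14 steps (steps 2 to 15, from 4 to 26); step 1 is a one-step branch.

**Step 9 (key step).** The most likely failure is capture of vinylketene 15 by the phenolic product or by itself (acylation and dimerisation competing with the [2+2] step). A second risk is sluggish ring opening of 3, which as a vinylogous ester is less prone to open than alkyl cyclobutenones, so that the temperature needed approaches the limit of the siloxyalkyne.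
Fallback: generate 15 without heat by 1,4-dehydrochlorination, keeping the same bond construction. The fallback sets out from 2 and 14. Conjugate addition of 2 to ethyl but-2-ynoate (cat. NaH, THF) gives ethyl (2E)-3-(allyloxy)but-2-enoate F1; any allyl ester formed by exchange converges in the next operation. Saponification with LiOH gives (2E)-3-(allyloxy)but-2-enoic acid F2, and 1-chloro-N,N,2-trimethylprop-1-en-1-amine converts it under neutral conditions into (2E)-3-(allyloxy)but-2-enoyl chloride F3. Slow addition of F3 to 14 and Et3N in toluene at 0 to 25 °C forms 15 in the presence of the alkyne; warming to 80 °C then takes 16 through 17 and 18. The fallback returns to the route at 19.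

**Step 1.** The most likely failure is cleavage of the strained four-membered ring by the alcohol (alcoholysis to acetoacetate-type esters) in competition with exchange at C3, because the same acid that activates C3 also activates the carbonyl.
Fallback: from 1, hydrolysis with dilute aqueous HCl gives cyclobutane-1,3-dione F4, whose enol is a strong acid. O-alkylation of F4 with 2 under Mitsunobu conditions (PPh3, DIAD, THF, 0 °C) returns to the route at 3.

**Step 6.** The most likely failure is poor facial selectivity: THF from the Grignard solution can break the chelate and allow Felkin–Anh addition to the erythro epimer. Partial epimerisation of 8 before addition is a second risk.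
Fallback: from 11 as a mixture of C1 epimers, oxidation with Dess–Martin periodinane gives (2S)-2-(benzyloxy)-1-[3,4-bis(benzyloxy)phenyl]pent-4-yn-1-one F5. Reduction of F5 by Noyori transfer hydrogenation (RuCl[(R,R)-TsDPEN](p-cymene), HCO2H/Et3N 5:2, rt) sets C1 by the catalyst and not by the substrate; the (R,R) ligand is the one expected to give 1S by the usual aryl ketone model. The fallback returns to the route at 11.

**Step 11.** The most likely failure is ionisation of the alkoxyphosphonium ion at the electron-rich benzylic carbon before the phenol attacks, leading to elimination towards the enol ether or to loss of stereochemical fidelity.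
Fallback: from 20, close the ring under thermodynamic control instead of by SN2 activation. Catalytic camphorsulfonic acid in CH2Cl2 at 0 °C ionises the benzylic alcohol and the phenol traps the cation. The 2,3-trans chroman with both substituents equatorial is the more stable product, and a cis isomer can equilibrate through the same cation. The fallback returns to the route at 21 and makes no new compound (F0).

## Further compounds

F1 | step 9 | ethyl (2E)-3-(allyloxy)but-2-enoate | CCOC(=O)/C=C(/OCC=C)C
F2 | step 9 | (2E)-3-(allyloxy)but-2-enoic acid | OC(=O)/C=C(/OCC=C)C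
F3 | step 9 | (2E)-3-(allyloxy)but-2-enoyl chloride | ClC(=O)/C=C(/OCC=C)C
F4 | step 1 | cyclobutane-1,3-dione | O=C1CC(=O)C1
F5 | step 6 | (2S)-2-(benzyloxy)-1-[3,4-bis(benzyloxy)phenyl]pent-4-yn-1-one | C#CC[C@H](OCc1ccccc1)C(=O)c1ccc(OCc2ccccc2)c(OCc2ccccc2)c1
F0 | step 11 | none | none
A1 | alternative 1 | 2-{[2,6-bis(methoxymethoxy)-4-(triisopropylsilyloxy)phenyl]methyl}-4,4,5,5-tetramethyl-1,3,2-dioxaborolane | COCOc1cc(O[Si](C(C)C)(C(C)C)C(C)C)cc(OCOC)c1CB1OC(C)(C)C(C)(C)O1
A2 | alternative 1 | 3,4-bis(benzyloxy)phenyl trifluoromethanesulfonate | O=S(=O)(Oc1ccc(OCc2ccccc2)c(OCc2ccccc2)c1)C(F)(F)F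
A3 | alternative 1 | (R)-2-{1-[3,4-bis(benzyloxy)phenyl]-3-[2,6-bis(methoxymethoxy)-4-(triisopropylsilyloxy)phenyl]propan-2-yl}-4,4,5,5-tetramethyl-1,3,2-dioxaborolane | COCOc1cc(O[Si](C(C)C)(C(C)C)C(C)C)cc(OCOC)c1C[C@H](B1OC(C)(C)C(C)(C)O1)Cc1ccc(OCc2ccccc2)c(OCc2ccccc2)c1
A4 | alternative 2 | 4-{(2R)-2-(benzyloxy)-3-[3,4-bis(benzyloxy)phenyl]propyl}-3,5-dihydroxyphenyl 3,4,5-tris(benzyloxy)benzoate | O=C(Oc1cc(O)c(C[C@H](OCc2ccccc2)Cc2ccc(OCc3ccccc3)c(OCc3ccccc3)c2)c(O)c1)c1cc(OCc2ccccc2)c(OCc2ccccc2)c(OCc2ccccc2)c1
A5 | alternative 2 | (2R,3S)-3-(benzyloxy)-2-[3,4-bis(benzyloxy)phenyl]-5-hydroxychroman-7-yl 3,4,5-tris(benzyloxy)benzoate (identical with 25) | O=C(Oc1cc(O)c2c(c1)O[C@H](c1ccc(OCc3ccccc3)c(OCc3ccccc3)c1)[C@@H](OCc1ccccc1)C2)c1cc(OCc2ccccc2)c(OCc2ccccc2)c(OCc2ccccc2)c1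
A6 | alternative 3 | 3-(benzyloxy)-2-(hydroxymethyl)-5-(triisopropylsilyloxy)phenol | OCc1c(O)cc(O[Si](C(C)C)(C(C)C)C(C)C)cc1OCc1ccccc1
A7 | alternative 3 | 5-(benzyloxy)-6-methylidene-3-(triisopropylsilyloxy)cyclohexa-2,4-dien-1-one | C=C1C(=O)C=C(O[Si](C(C)C)(C(C)C)C(C)C)C=C1OCc1ccccc1
A8 | alternative 3 | (E)-{2-[3,4-bis(benzyloxy)phenyl]ethenyl}dimethyl(phenyl)silane | C[Si](C)(/C=C/c1ccc(OCc2ccccc2)c(OCc2ccccc2)c1)c1ccccc1
A9 | alternative 3 | (2R,3S)-5-(benzyloxy)-2-[3,4-bis(benzyloxy)phenyl]-3-[dimethyl(phenyl)silyl]-7-(triisopropylsilyloxy)chromane | CC(C)[Si](C(C)C)(C(C)C)Oc1cc(OCc3ccccc3)c2c(c1)O[C@H](c1ccc(OCc3ccccc3)c(OCc3ccccc3)c1)[C@@H]([Si](C)(C)c1ccccc1)C2
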